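(The numbers in the tables were generated by integration for substances that don't exist, noise included.)

No run reports the reagent, so you cannot read how much of it remains. Yet the next charge hangs on that: decide between the two flasks below.

all flasks: substrate 20 mM
- alpha: reagent 36 mM; capture agent 20 mM; run made earlier
- eta: reagent 40 mM; capture agent 20 mM; run made earlier
- delta: reagent 54 mM; capture agent 20 mM; run made earlier
- south: reagent 30.0 mM; capture agent 20.0 mM; time 4.0 h
- south-east: reagent 60.0 mM; capture agent 20.0 mM; time 4.0 h

| run | time / h | substrate / % | bis adduct / % |
|---|---|---|---|
| alpha | 0.250 | 83.9 | 0.2 |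
| alpha | 0.667 | 66.1 | 0.6 |
| alpha | 1.33 | 49.3 | 1.7 |
| alpha | 2.00 | 39.2 | 2.9 |
| alpha | 3.00 | 28.3 | 4.6 |
| eta | 0.250 | 82.7 | 0 |
| eta | 0.417 | 73.4 | 0.5 |
| eta | 0.833 | 57.9 | 1.4 |
| eta | 1.33 | 44.9 | 1.9 |
| eta | 3.00 | 24.9 | 5.6 |
| delta | 0.500 | 61.9 | 1.1 |
| delta | 1.00 | 42.4 | 2.2 |
| delta | 1.50 | 30.6 | 5.1 |
| delta | 2.50 | 17.8 | 8.0 |
| delta | 3.00 | 14.5 | 8.8 |

(scatter of a reading: 0.3 percentage points)

- the earlier runs were read with a standard deviation of 0.3 percentage points

1. part of the substrate that has reacted at the end, south
2. part of the substrate that has reacted at the end, south-east
3. what raising the concentration of reagent from its lowest to its highest value here does to the part of the substrate that has reacted (changes below 5 percentage points count as none) (no change / it falls / it rises)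

Assume the substrate A is lost at rate k·A·B, with B the free reagent. Then the slope of ln A is k·B, and one slope over another gives a ratio of reagent with k gone. Define the reagent cost n as reagent lost per substrate lost, one rate over the other, so that time drops out.

In alpha, the late slope over the first is 0.464. Set that equal to the ratio of free reagent in the two spans, each taken as the charge minus n times the mean substrate lost in that span, and solve: n is 1.54, the reagent cost of alpha. The first slope then reads k as 21.0 M⁻¹ h⁻¹.

Delta gives a ratio of 0.427 and a cost of 2.04, higher than alpha's. These are readings, and they carry the scatter of 0.3 points. Use alpha's on south and delta's on south-east.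

Let D be the reagent charge Bc minus n times the substrate charge Ac. Then B equals D plus n·A, and B/A grows as exp(kDt), so A equals D/((Bc/Ac)·exp(kDt) − n).

South has D of −0.866 mM: the charge about matches the cost, and neither side is clearly the limiting reagent. My reckoning gives 70.8% reacted in south.

South-east has D of 19.2 mM and gives 92.6%. That is a rise of 22 points, above the margin, so charge the larger amount if conversion is the aim.

The forecast says 70% for south and 91% for south-east. Of the part reacted it says: it rises. One of its grounds is that “the initial rate scales with reagent”. Its south-east figure is lower than mine.

The part reacted is 70.7% in south and 93.7% in south-east: it rises, by 23 points.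

    substrate + reagent → single product + released group (k = 21.0 M⁻¹ h⁻¹)
    reagent + single product → bis adduct + released group (k = 2.60 M⁻¹ h⁻¹)
    reagent + released group ⇌ idle adduct, settled at all times (K = 84.0 M⁻¹)
    substrate + bis adduct → side product (k = 1.60 M⁻¹ h⁻¹)
    single product + capture agent → trapped intermediate (k = 18.0 M⁻¹ h⁻¹)

At the end of south, idle adduct holds 6.32 mM. Put alpha's cost on the substrate lost in south: it leaves 27.3% of the charged reagent free, and the flask shows 29.1%.

Now take a neighbour flask, south with 75 mM of reagent. Delta's cost gives D of 34.2 mM and 97.3% reacted. The computed flask gives 97.5%.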